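**Retrosynthetic overview**
- Bilagrewin ⇐ selective allylic oxidation of the (7S,8S)-diol ⇐ hydride removal of a camphorsultam from the C9 acyl group of a trans-2-aryl-1,4-benzodioxane.
- The dioxane ring, the only ring made, ⇐ one-flask oxidative 8–O–4′ radical cross-coupling of N-sinapoyl-(2R)-bornane-10,2-sultam with unprotected 5-hydroxyconiferaldehyde, then closure of the 5′-OH onto the quinone methide.
- Ring-forming order: C8–O4′ bond first (sets C8 under sultam control), then C7–O5′ closure (sets C7 trans); both benzene rings are bought.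
- N-sinapoyl sultam ⇐ Heck reaction of N-acryloyl sultam with 4-bromo-2,6-dimethoxyphenol; 5-hydroxyconiferaldehyde ⇐ Wittig homologation of 5-hydroxyvanillin.

Assumption: the acyl radical derived from 6 is attacked on its Cα-Re face (anti to the lower sulfonyl oxygen of the (2R)-sultam), giving (8R)-11; if experiment shows the opposite sense, the enantiomeric sultam is used and nothing else changes.

Numbering: C7 is the aryl-bearing carbon (benzodioxine C3), C8 the carbon bearing C9 (benzodioxine C2); primed positions belong to the ring B (catechol) unit.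

**Route**

Step 1
Reactants: 1 (1S)-(−)-2,10-camphorsultam [(2R)-bornane-10,2-sultam]; 2 acryloyl chloride
Product: 4 N-acryloyl-(2R)-bornane-10,2-sultam, via sodium sultamide 3 (not isolated)
Conditions: NaH (1.1 equiv), toluene, 0 °C to rt; then 2 (1.2 equiv), BHT (trace), 0 °C to rt
Reagents that add atoms: none
Why: N-acylation of the sodium sultamide by an acid chloride (nucleophilic acyl substitution) is the standard high-yielding way to attach this auxiliary, and no stereocentre is touched.

Step 2
Reactants: 4 N-acryloyl-(2R)-bornane-10,2-sultam; 5 4-bromo-2,6-dimethoxyphenol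
Product: 6 N-[(E)-3-(4-hydroxy-3,5-dimethoxyphenyl)prop-2-enoyl]-(2R)-bornane-10,2-sultam (N-sinapoyl sultam)
Conditions: Pd(OAc)2 (3 mol %), P(o-tol)3 (6 mol %), NaOAc (1.5 equiv), BHT (trace), DMF, 110 °C
Reagents that add atoms: none
Why: Mizoroki–Heck reaction, in which zerovalent palladium inserts into the C–Br bond, the aryl group adds to the terminal carbon of the acrylimide and syn β-hydride elimination gives only the E-cinnamoyl imide, with the free phenol tolerated by the weak acetate base.

Step 3
Reactants: 7 5-hydroxyvanillin (3,4-dihydroxy-5-methoxybenzaldehyde); 8 (triphenylphosphoranylidene)acetaldehyde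
Product: 9 5-hydroxyconiferaldehyde [(E)-3-(3,4-dihydroxy-5-methoxyphenyl)prop-2-enal]
Conditions: 8 (1.3 equiv), toluene–THF 1:1, 80 °C, Ar
Reagents that add atoms: none
Why: Wittig olefination with a formyl-stabilised ylide is E-selective and, because the ylide is too weakly basic to be consumed irreversibly by the phenols and the product enal is less electrophilic than the aryl aldehyde, gives the two-carbon homologue without catechol protection.

Step 4
Reactants: 6 N-sinapoyl sultam; 9 5-hydroxyconiferaldehyde
Product: 11 N-{[(2R,3S)-3-(4-hydroxy-3,5-dimethoxyphenyl)-8-methoxy-6-[(E)-3-oxoprop-1-enyl]-2,3-dihydro-1,4-benzodioxin-2-yl]carbonyl}-(2R)-bornane-10,2-sultam (trans; 7S,8R), via quinone methide 10 (not isolated)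
Conditions: Ag2CO3 (2.5 equiv), toluene–acetone 2:1, 25 °C, dark, 6 added over 6 h; chromatography then crystallisation to a single diastereomer
Reagents that add atoms: none
Why: Proposed new method: monovalent silver oxidises both phenols to phenoxyl radicals; the O4′-centred semiquinone of 9 (the oxygen para to the enal) couples with C8 of the sinapoyl radical on the Cα-Re face left open by the sultam (C=O anti to SO2, s-cis radical), which sets C8 as R, and the neighbouring 5′-OH then adds to C7 of quinone methide 10 anti to the acyl group, closing the dioxane ring trans (C7 S); the closest known reactions are the racemic Ag2CO3 benzodioxane synthesis from catechols and p-hydroxycinnamyl partners and the camphorsultam-controlled oxidative 8–5′ dimerisation of feruloyl sultams.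

Step 5
Reactants: 11 trans-benzodioxane acyl sultam (7S,8R)
Product: 12 (E)-3-[(2S,3S)-3-(4-hydroxy-3,5-dimethoxyphenyl)-2-(hydroxymethyl)-8-methoxy-2,3-dihydro-1,4-benzodioxin-6-yl]prop-2-en-1-ol (7S,8S-diol)
Conditions: LiBH4 (5 equiv), MeOH (5 equiv), THF, 0 °C; aq NH4Cl
Reagents that add atoms: none
Why: Hydride reductive cleavage of the N-acyl sultam (standard auxiliary removal to the primary alcohol, with 1 recovered) is accompanied by 1,2-reduction of the enal, and at 0 °C hydride addition to the activated α-aryloxy imide outruns enolisation, so C8 keeps its configuration (the descriptor changes from R to S only through the priority change) and no new stereocentre forms.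

Step 6
Reactants: 12 (7S,8S)-diol
Product: 13 bilagrewin, (E)-3-[(2S,3S)-3-(4-hydroxy-3,5-dimethoxyphenyl)-2-(hydroxymethyl)-8-methoxy-2,3-dihydro-1,4-benzodioxin-6-yl]prop-2-enal
Conditions: DDQ (1.1 equiv), THF, 0 °C to rt
Reagents that add atoms: none
Why: DDQ dehydrogenation by hydride abstraction from the allylic carbinol conjugated with the para-alkoxy arene is selective for cinnamyl-type alcohols over the saturated primary alcohol, is the standard conversion of phenolic cinnamyl alcohols into cinnamaldehydes, and leaves both stereocentres untouched.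

**Compound list**

1 | (1S)-(−)-2,10-camphorsultam, (2R)-bornane-10,2-sultam | CC1(C)[C@@H]2CC[C@]13CS(=O)(=O)N[C@@H]3C2 | starting material
2 | acryloyl chloride | C=CC(Cl)=O | starting material
3 | sodium salt of 1 (sodium sultamide) | [Na+].CC1(C)[C@@H]2CC[C@]13CS(=O)(=O)[N-][C@@H]3C2 | intermediate
4 | N-acryloyl-(2R)-bornane-10,2-sultam | C=CC(=O)N1[C@@H]2C[C@H]3CC[C@]2(CS1(=O)=O)C3(C)C | intermediate
5 | 4-bromo-2,6-dimethoxyphenol | COc1cc(Br)cc(OC)c1O | starting material
6 | N-[(E)-sinapoyl]-(2R)-bornane-10,2-sultam | COc1cc(/C=C/C(=O)N2[C@@H]3C[C@H]4CC[C@]3(CS2(=O)=O)C4(C)C)cc(OC)c1O | intermediate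
7 | 5-hydroxyvanillin | COc1cc(C=O)cc(O)c1O | starting material
8 | (triphenylphosphoranylidene)acetaldehyde | O=CC=P(c1ccccc1)(c1ccccc1)c1ccccc1 | starting material
9 | 5-hydroxyconiferaldehyde | COc1cc(/C=C/C=O)cc(O)c1O | intermediate
10 | (8R)-8–O–4′ quinone methide: sultam imide of (2R)-2-[2-hydroxy-6-methoxy-4-[(E)-3-oxoprop-1-enyl]phenoxy]-3-(3,5-dimethoxy-4-oxocyclohexa-2,5-dien-1-ylidene)propanoic acid | COC1=CC(=C[C@@H](Oc2c(O)cc(/C=C/C=O)cc2OC)C(=O)N2[C@@H]3C[C@H]4CC[C@]3(CS2(=O)=O)C4(C)C)C=C(OC)C1=O | intermediate
11 | trans-(7S,8R) benzodioxane acyl sultam: sultam imide of (2R,3S)-3-(4-hydroxy-3,5-dimethoxyphenyl)-8-methoxy-6-[(E)-3-oxoprop-1-enyl]-2,3-dihydro-1,4-benzodioxine-2-carboxylic acid | COc1cc([C@@H]2Oc3cc(/C=C/C=O)cc(OC)c3O[C@H]2C(=O)N2[C@@H]3C[C@H]4CC[C@]3(CS2(=O)=O)C4(C)C)cc(OC)c1O | intermediate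
12 | (7S,8S)-diol: (E)-3-[(2S,3S)-3-(4-hydroxy-3,5-dimethoxyphenyl)-2-(hydroxymethyl)-8-methoxy-2,3-dihydro-1,4-benzodioxin-6-yl]prop-2-en-1-ol | COc1cc([C@@H]2Oc3cc(/C=C/CO)cc(OC)c3O[C@H]2CO)cc(OC)c1O | intermediate
13 | bilagrewin | COc1cc([C@@H]2Oc3cc(/C=C/C=O)cc(OC)c3O[C@H]2CO)cc(OC)c1O | target

**Count and risks**

Total step count: 6. Longest linear sequence: 5 (steps 1, 2, 4, 5, 6); step 3 is the side branch.

Three steps most likely to fail:

Step 4 (cross-coupling and ring closure). The risks are 8–8′ homo-coupling of 6, over-oxidation of 9 to its o-quinone (which would favour the other regioisomer), modest facial selectivity, and base-mediated opening and reclosure of 11. The fallback sets out from 9 and drops the auxiliary. Ag2CO3 coupling of 9 with commercial sinapyl alcohol F1 in toluene–acetone proceeds through the racemic quinone methide F2 and gives the trans-benzodioxane directly as a racemate, that is 13 together with ent-bilagrewin F3. The two are separated by preparative HPLC on a chiral stationary phase. This comes back to the route at 13 and makes steps 1, 2, 5 and 6 unnecessary.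

Step 3 (Wittig on the unprotected catechol aldehyde). The risks are low conversion of the phenoxide-deactivated aldehyde and double homologation. The fallback sets out from 7 and carries the side chain at the ester level. Knoevenagel–Doebner condensation with malonic acid (pyridine, piperidine, 80 °C) gives 5-hydroxyferulic acid F4, and MeOH with catalytic H2SO4 gives methyl 5-hydroxyferulate F5. F5 replaces 9 in the Ag2CO3 coupling with 6 and passes through the ester quinone methide F6 to the ester imide F7. Excess i-Bu2AlH (CH2Cl2–THF, −78 to 0 °C) then reduces the cinnamate and the acyl sultam together. This comes back to the route at 12.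

Step 2 (Heck reaction). The risks are slow oxidative addition into the electron-rich bromophenol and oxa-Michael addition or polymerisation of 4. The fallback sets out from 1 and builds the imide by acylation. Sinapic acid F8 is acetylated (Ac2O, pyridine) to 4-O-acetylsinapic acid F9 and converted with oxalyl chloride and catalytic DMF into 4-O-acetylsinapoyl chloride F10. F10 acylates sodium sultamide 3 to give N-(4-O-acetylsinapoyl)-(2R)-bornane-10,2-sultam F11. Pyrrolidine in CH2Cl2 at 0 °C removes the aryl acetate chemoselectively. This comes back to the route at 6 and makes step 1 unnecessary.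

Further compounds
F1 | step 4 | sinapyl alcohol | COc1cc(/C=C/CO)cc(OC)c1O
F2 | step 4 | racemic 8–O–4′ quinone methide from F1 and 9 | COC1=CC(=CC(CO)Oc2c(O)cc(/C=C/C=O)cc2OC)C=C(OC)C1=O
F3 | step 4 | ent-bilagrewin (7R,8R) | COc1cc([C@H]2Oc3cc(/C=C/C=O)cc(OC)c3O[C@@H]2CO)cc(OC)c1O
F4 | step 3 | 5-hydroxyferulic acid | COc1cc(/C=C/C(=O)O)cc(O)c1O
F5 | step 3 | methyl 5-hydroxyferulate | COC(=O)/C=C/c1cc(O)c(O)c(OC)c1
F6 | step 3 | (8R)-quinone methide, methyl ester analogue of 10 | COC1=CC(=C[C@@H](Oc2c(O)cc(/C=C/C(=O)OC)cc2OC)C(=O)N2[C@@H]3C[C@H]4CC[C@]3(CS2(=O)=O)C4(C)C)C=C(OC)C1=O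
F7 | step 3 | trans-(7S,8R) benzodioxane acyl sultam, methyl cinnamate analogue of 11 | COc1cc([C@@H]2Oc3cc(/C=C/C(=O)OC)cc(OC)c3O[C@H]2C(=O)N2[C@@H]3C[C@H]4CC[C@]3(CS2(=O)=O)C4(C)C)cc(OC)c1O
F8 | step 2 | sinapic acid | COc1cc(/C=C/C(=O)O)cc(OC)c1O
F9 | step 2 | 4-O-acetylsinapic acid | COc1cc(/C=C/C(=O)O)cc(OC)c1OC(C)=O
F10 | step 2 | 4-O-acetylsinapoyl chloride | COc1cc(/C=C/C(Cl)=O)cc(OC)c1OC(C)=O
F11 | step 2 | N-(4-O-acetylsinapoyl)-(2R)-bornane-10,2-sultam | COc1cc(/C=C/C(=O)N2[C@@H]3C[C@H]4CC[C@]3(CS2(=O)=O)C4(C)C)cc(OC)c1OC(C)=O
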